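Ring B is disconnected at C-1–C-8a and C-4–C-4a. C-1 to C-4, with oxygen at C-2 and the bromocyclopentyl ring A on C-3, form a 2-silyloxybutadiene; the C-4a–C-8a edge of ring C is the α,β-bond of a 3-methylcyclohex-2-enone whose β-carbon is the methyl-bearing C-8a. One Lewis-acid-promoted Diels–Alder reaction joins the halves, closes ring B and sets the quaternary C-8a under control of a silyloxy group at C-8. The diene comes from (1R,4S)-camphanic acid by a catalyst-controlled reduction and one inversion; the dienophile from 3-methylcyclohexenone by γ-hydroxylation and enzymatic resolution. Oxygenation at C-4a, methyl addition at C-5 and inversion at C-8 follow.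

Key step: step 11

Remarks on the chemistry
- Locants of all bicyclic compounds follow the target (C-1 to C-8a; ring B = C-1 to C-4a/C-8a, ring C = C-4a to C-8a). The cyclopentane (ring A) is primed: C-1' quaternary, C-2' CMe2, C-3' CHBr.
- Structure check: diene 13, dienophile 18 and adduct 19 agree with the target atom by atom and in configuration; no correction was needed.
- Ring A: the C-3' bromine is cis to the C-1' carbon substituent, the position a carboxyl holds in (1S,3R)-camphoric acid. Putting bromine there from that acid needs net retention, which neither a radical bromodecarboxylation (no facial control) nor retentive oxygenation followed by SN2 gives. Ring A is therefore taken from commercial (1R,4S)-camphanic acid (also the classical bromination/hydrolysis product of that camphoric acid), and C-3' is set by a catalyst-controlled ketone reduction and one inversion.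
- C-8: the cycloadduct carries its oxygen on the face that bromine holds in the target, so C-8 needs oxidation, axial-selective reduction and one inversion.
- Assumption (step 9): the lipase acylates the R alcohol, the usual preference when the alkene carbon is the larger carbinol substituent.

Step 1
Reactants: 1 (1R,4S)-camphanic acid
Product: 4 (1S)-1,2,2-trimethyl-3-oxocyclopentane-1-carboxylic acid, via camphanoyl azide 2 (not isolated), via bridgehead isocyanate 3 (not isolated)
Conditions: (PhO)2P(O)N3, Et3N, PhMe, 20 → 90 °C; then 2 M HCl, dioxane, 70 °C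
Reagents that add atoms: water, O
Why: Curtius rearrangement moves the bridgehead carbon to nitrogen with retention, and acid hydrolysis of the α-acyloxy isocyanate (an N,O-acetal carbon) releases the C-3' ketone and the C-1' carboxylic acid together, a known degradation of α-oxygenated acids to carbonyl compounds; the quaternary C-1' centre comes unchanged from the starting material.

Step 2
Reactants: 4 (1S)-1,2,2-trimethyl-3-oxocyclopentane-1-carboxylic acid
Product: 6 (1S,3S)-3-hydroxy-1,2,2-trimethylcyclopentane-1-carboxylic acid, via trimethylsilyl ester 5 (not isolated)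
Conditions: TMSCl, Et3N, Et2O, 0 °C, filter, concentrate; then (R)-Me-CBS oxazaborolidine (C18H20BNO, 20 mol %), BH3·SMe2, THF, −20 °C; then MeOH, 1 M HCl
Reagents that add atoms: none
Why: Corey–Bakshi–Shibata reduction: the catalyst distinguishes the quaternary C-2' (large) from the C-4' methylene (small) and should deliver hydride to give the 3'S carbinol (hydroxyl trans to the carboxyl) under reagent control; the transient silyl ester shields the acid from borane, and any cis epimer would lactonise and be removed as a neutral by-product.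

Step 3
Reactants: 6 (1S,3S)-3-hydroxy-1,2,2-trimethylcyclopentane-1-carboxylic acid
Product: 7 1-[(1S,3S)-3-hydroxy-1,2,2-trimethylcyclopentyl]ethan-1-one
Conditions: MeLi (4 equiv), Et2O, 0 → 20 °C; inverse quench into cold 1 M HCl
Reagents that add atoms: methyllithium, [Li]C
Why: Ketone synthesis by organolithium addition to a lithium carboxylate: the dilithium gem-diolate does not collapse until hydrolysis, so addition stops at the methyl ketone; the C-3' alkoxide is a spectator and no stereocentre is touched.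

Step 4
Reactants: 7 1-[(1S,3S)-3-hydroxy-1,2,2-trimethylcyclopentyl]ethan-1-one
Product: 9 1-[(1S,3S)-3-hydroxy-1,2,2-trimethylcyclopentyl]ethenyl trifluoromethanesulfonate, via dipotassium alkoxide enolate 8 (not isolated)
Conditions: KN(SiMe3)2 (2.2 equiv), THF, −78 °C; then PhNTf2 (1.05 equiv), −78 → 0 °C
Reagents that add atoms: N-phenylbis(trifluoromethanesulfonimide), FC(F)(F)S(=O)(=O)N(c1ccccc1)S(=O)(=O)C(F)(F)F
Why: Enol triflate formation by O-sulfonylation of the only possible enolate; N-phenyltriflimide reacts with the enolate oxygen far faster than with the hindered secondary alkoxide, and removing the carbonyl group now prevents it from attacking C-3' from the rear in step 5.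

Step 5
Reactants: 9 1-[(1S,3S)-3-hydroxy-1,2,2-trimethylcyclopentyl]ethenyl trifluoromethanesulfonate
Product: 10 1-[(1S,3R)-3-bromo-1,2,2-trimethylcyclopentyl]ethenyl trifluoromethanesulfonate
Conditions: CBr4, PPh3, PhMe, 0 → 60 °C
Reagents that add atoms: tetrabromomethane, BrC(Br)(Br)Br
Why: Appel reaction: bromide displaces the alkoxyphosphonium group from the rear (SN2), inverting C-3' and placing bromine cis to the C-1' carbon substituent; with no carbonyl on C-1' there is no neighbouring-group participation, and the neutral non-ionising medium works against elimination and methyl migration.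

Step 6
Reactants: 10 1-[(1S,3R)-3-bromo-1,2,2-trimethylcyclopentyl]ethenyl trifluoromethanesulfonate
Product: 12 3-[(1R,3R)-3-bromo-1,2,2-trimethylcyclopentyl]but-3-en-2-one, via 2-ethoxydiene 11 (not isolated)
Conditions: Bu3SnC(OEt)=CH2, Pd(PPh3)4 (5 mol %), LiCl, CuI (10 mol %), THF, 65 °C; then 1 M HCl, 20 °C
Reagents that add atoms: tributyl(1-ethoxyvinyl)stannane, CCCC[Sn](CCCC)(CCCC)C(=C)OCC; water, O
Why: Stille coupling of the enol triflate with an acetyl-anion equivalent, then hydrolysis of the enol ether, should give the α-methylene ketone; the hindered secondary alkyl bromide does not undergo oxidative addition to Pd(PPh3)4 under these conditions.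

Step 7
Reactants: 12 3-[(1R,3R)-3-bromo-1,2,2-trimethylcyclopentyl]but-3-en-2-one
Product: 13 tert-butyl({3-[(1R,3R)-3-bromo-1,2,2-trimethylcyclopentyl]buta-1,3-dien-2-yl}oxy)dimethylsilane
Conditions: TBSOTf, Et3N, CH2Cl2, −78 → 0 °C
Reagents that add atoms: tert-butyldimethylsilyl trifluoromethanesulfonate, CC(C)(C)[Si](C)(C)OS(=O)(=O)C(F)(F)F
Why: Silyl enol ether formation by soft enolisation: the methyl group is the only enolisable position, so O-silylation gives the 2-silyloxy-1,3-diene directly.

Step 8
Reactants: 14 3-methylcyclohex-2-en-1-one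
Product: 16 rac-4-hydroxy-3-methylcyclohex-2-en-1-one, via dienyl acetate 15 (not isolated)
Conditions: isopropenyl acetate, TsOH (cat.), 95 °C, evaporate; then mCPBA, NaHCO3, CH2Cl2/H2O, 0 °C
Reagents that add atoms: 3-chloroperbenzoic acid, OOC(=O)c1cccc(Cl)c1
Why: Acid-catalysed enol acetylation gives the thermodynamic linear dienyl acetate, whose remote trisubstituted double bond is epoxidised; opening of the epoxide by the enol acetate (a vinylogous Rubottom-type γ-hydroxylation) returns the enone with the new hydroxyl at C-4, as the racemate.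

Step 9
Reactants: 16 rac-4-hydroxy-3-methylcyclohex-2-en-1-one
Product: 17 (4S)-4-hydroxy-3-methylcyclohex-2-en-1-one
Conditions: Burkholderia cepacia lipase (Amano PS), vinyl acetate, t-BuOMe, 30 °C, run just past half conversion
Reagents that add atoms: none
Why: Enzymatic kinetic resolution by irreversible transesterification: the lipase is expected to acetylate the R alcohol, so the S alcohol is recovered unreacted and separated from the acetate by chromatography.

Step 10
Reactants: 17 (4S)-4-hydroxy-3-methylcyclohex-2-en-1-one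
Product: 18 (4S)-4-[(tert-butyldimethylsilyl)oxy]-3-methylcyclohex-2-en-1-one
Conditions: TBSCl, imidazole, DMF, 20 °C
Reagents that add atoms: tert-butyldimethylsilyl chloride, CC(C)(C)[Si](C)(C)Cl
Why: Standard silylation of the secondary allylic alcohol; the bulky silyloxy group is the element that shields one face of the enone in step 11.

Step 11
Reactants: 13 tert-butyl({3-[(1R,3R)-3-bromo-1,2,2-trimethylcyclopentyl]buta-1,3-dien-2-yl}oxy)dimethylsilane; 18 (4S)-4-[(tert-butyldimethylsilyl)oxy]-3-methylcyclohex-2-en-1-one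
Product: 19 (4aR,8S,8aS)-3-[(1R,3R)-3-bromo-1,2,2-trimethylcyclopentyl]-2,8-bis[(tert-butyldimethylsilyl)oxy]-8a-methyl-4,4a,6,7,8,8a-hexahydronaphthalen-5(1H)-one
Conditions: Me2AlCl (1.2 equiv), CH2Cl2, −78 → −20 °C; Et3N, then aq. NaHCO3
Reagents that add atoms: none
Why: The aluminium Lewis acid binds the enone carbonyl and lowers its LUMO, so the electron-rich 2-silyloxydiene adds in a normal-demand Diels–Alder reaction that is concerted but strongly asynchronous (a stepwise Mukaiyama–Michael/Michael course would form the same bonds). The closest known reaction type is the Lewis-acid-promoted cycloaddition of 2-silyloxybutadienes with 3-methylcyclohex-2-enones to angularly methylated cis-octalones. Ring B closes as a six-membered ring by [4+2] cycloaddition, suprafacial on both partners and therefore cis-fused. C-8a is set by approach of the diene to the enone face opposite the C-8 silyloxy group, and C-4a follows from the suprafacial addition (its configuration is erased in step 13). The step needs regioselectivity, secured by the silyloxy group, which makes the adjacent CH2 terminus (C-1) the nucleophilic end that bonds to the β-carbon C-8a, and facial selectivity, secured by the C-8 substituent. The quaternary substituent on the internal diene carbon holds the diene s-cis, and Me2AlCl scavenges protic acid that would desilylate it.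

Step 12
Reactants: 19 (4aR,8S,8aS)-3-[(1R,3R)-3-bromo-1,2,2-trimethylcyclopentyl]-2,8-bis[(tert-butyldimethylsilyl)oxy]-8a-methyl-4,4a,6,7,8,8a-hexahydronaphthalen-5(1H)-one
Product: 20 (4aR,8S,8aS)-3-[(1R,3R)-3-bromo-1,2,2-trimethylcyclopentyl]-8-[(tert-butyldimethylsilyl)oxy]-8a-methyl-1,4a,6,7,8,8a-hexahydronaphthalene-2,5-dione
Conditions: Pd(OAc)2 (1.1 equiv), MeCN, 40 °C
Reagents that add atoms: none
Why: Saegusa–Ito oxidation: palladium diacetate turns the silyl enol ether into an oxa-π-allyl palladium species at C-3, and β-hydride elimination can only take a C-4 hydrogen (C-1' has none), so the C-3=C-4 enone should form regiospecifically; the secondary silyl ether and the C-5 ketone are inert.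

Step 13
Reactants: 20 (4aR,8S,8aS)-3-[(1R,3R)-3-bromo-1,2,2-trimethylcyclopentyl]-8-[(tert-butyldimethylsilyl)oxy]-8a-methyl-1,4a,6,7,8,8a-hexahydronaphthalene-2,5-dione
Product: 22 (4aR,8S,8aR)-3-[(1R,3R)-3-bromo-1,2,2-trimethylcyclopentyl]-8-[(tert-butyldimethylsilyl)oxy]-4a-hydroxy-8a-methyl-1,4a,6,7,8,8a-hexahydronaphthalene-2,5-dione, via potassium dienolate 21 (not isolated)
Conditions: KN(SiMe3)2 (1.1 equiv), THF, −78 → −40 °C; then 2-(phenylsulfonyl)-3-phenyloxaziridine, −78 °C; aq. NH4Cl
Reagents that add atoms: 2-(benzenesulfonyl)-3-phenyloxaziridine, O=S(=O)(c1ccccc1)N1OC1c1ccccc1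
Why: Davis oxidation of an enolate: the C-4a hydrogen, α to the C-5 ketone and γ to the enone, is by far the most acidic; the planar dienolate should be oxygenated at C-4a (C-3 is buried by the quaternary C-1') from the face opposite the C-8a methyl, which sets the 4a-hydroxyl trans to the methyl and makes the ring fusion trans.

Step 14
Reactants: 22 (4aR,8S,8aR)-3-[(1R,3R)-3-bromo-1,2,2-trimethylcyclopentyl]-8-[(tert-butyldimethylsilyl)oxy]-4a-hydroxy-8a-methyl-1,4a,6,7,8,8a-hexahydronaphthalene-2,5-dione
Product: 23 (4aR,5R,8S,8aR)-3-[(1R,3R)-3-bromo-1,2,2-trimethylcyclopentyl]-8-[(tert-butyldimethylsilyl)oxy]-4a,5-dihydroxy-5,8a-dimethyl-4a,5,6,7,8,8a-hexahydronaphthalen-2(1H)-one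
Conditions: MeMgBr (2.5 equiv), THF, −78 → −20 °C; aq. NH4Cl
Reagents that add atoms: methylmagnesium bromide, C[Mg]Br
Why: Grignard addition: the first equivalent forms the C-4a magnesium alkoxide, which activates the neighbouring C-5 carbonyl ahead of the hindered conjugated C-2 carbonyl; methyl should enter equatorially from the alkoxide face because the axial path is closed by the 1,3-diaxial C-8a methyl, giving the equatorial 5-methyl and axial 5-hydroxyl (trans-diaxial 4a,5-diol).

Step 15
Reactants: 23 (4aR,5R,8S,8aR)-3-[(1R,3R)-3-bromo-1,2,2-trimethylcyclopentyl]-8-[(tert-butyldimethylsilyl)oxy]-4a,5-dihydroxy-5,8a-dimethyl-4a,5,6,7,8,8a-hexahydronaphthalen-2(1H)-one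
Product: 24 (4aR,5R,8S,8aR)-3-[(1R,3R)-3-bromo-1,2,2-trimethylcyclopentyl]-4a,5,8-trihydroxy-5,8a-dimethyl-4a,5,6,7,8,8a-hexahydronaphthalen-2(1H)-one
Conditions: HF·pyridine, THF, 0 → 20 °C
Reagents that add atoms: none
Why: Fluoride-mediated desilylation of the secondary silyl ether under buffered conditions that should leave the tertiary alcohols and the γ-hydroxy enone untouched.

Step 16
Reactants: 24 (4aR,5R,8S,8aR)-3-[(1R,3R)-3-bromo-1,2,2-trimethylcyclopentyl]-4a,5,8-trihydroxy-5,8a-dimethyl-4a,5,6,7,8,8a-hexahydronaphthalen-2(1H)-one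
Product: 25 (4aR,5R,8aS)-3-[(1R,3R)-3-bromo-1,2,2-trimethylcyclopentyl]-4a,5-dihydroxy-5,8a-dimethyl-1,4a,5,6,7,8a-hexahydronaphthalene-2,8-dione
Conditions: Dess–Martin periodinane, NaHCO3, CH2Cl2, 20 °C
Reagents that add atoms: none
Why: Dess–Martin oxidation converts the only secondary alcohol into the C-8 ketone; tertiary alcohols are inert, and the buffered neutral medium avoids retro-aldol cleavage of the resulting β-hydroxy ketone.

Step 17
Reactants: 25 (4aR,5R,8aS)-3-[(1R,3R)-3-bromo-1,2,2-trimethylcyclopentyl]-4a,5-dihydroxy-5,8a-dimethyl-1,4a,5,6,7,8a-hexahydronaphthalene-2,8-dione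
Product: 26 (4aR,5R,8R,8aR)-3-[(1R,3R)-3-bromo-1,2,2-trimethylcyclopentyl]-4a,5,8-trihydroxy-5,8a-dimethyl-4a,5,6,7,8,8a-hexahydronaphthalen-2(1H)-one
Conditions: LiBH(s-Bu)3 (3.3 equiv), THF, −78 → −40 °C; aq. NH4Cl
Reagents that add atoms: none
Why: Hindered-hydride (L-Selectride) reduction: axial approach to C-8 is blocked by the 1,3-diaxial C-4a alkoxide, so hydride should add equatorially and give the axial 8-alcohol trans to the C-8a methyl; the enone should survive because C-4 is shielded on one face by the C-4a alkoxide and on the other by the C-8a methyl, and C-3 carries the quaternary cyclopentyl group.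

Step 18
Reactants: 26 (4aR,5R,8R,8aR)-3-[(1R,3R)-3-bromo-1,2,2-trimethylcyclopentyl]-4a,5,8-trihydroxy-5,8a-dimethyl-4a,5,6,7,8,8a-hexahydronaphthalen-2(1H)-one
Product: 27 (4aR,5R,8S,8aS)-8-bromo-3-[(1R,3R)-3-bromo-1,2,2-trimethylcyclopentyl]-4a,5-dihydroxy-5,8a-dimethyl-4a,5,6,7,8,8a-hexahydronaphthalen-2(1H)-one
Conditions: CBr4, P(n-C8H17)3, PhMe, 70 °C
Reagents that add atoms: tetrabromomethane, BrC(Br)(Br)Br
Why: Appel reaction: the axial secondary alkoxyphosphonium group should be displaced by bromide from the equatorial direction with inversion, giving the equatorial 8-bromide cis to the C-8a methyl; the two tertiary hydroxyls are too hindered to be activated under these conditions.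

Compound list
1 | (1R,4S)-4,7,7-trimethyl-3-oxo-2-oxabicyclo[2.2.1]heptane-1-carboxylic acid, (1R,4S)-camphanic acid | CC1(C)[C@@]2(C(O)=O)CC[C@]1(C)C(=O)O2 | starting material
2 | (1R,4S)-camphanoyl azide (formed in the flask) | CC1(C)[C@@]2(C(=O)N=[N+]=[N-])CC[C@]1(C)C(=O)O2 | intermediate
3 | (1R,4S)-1-isocyanato-4,7,7-trimethyl-2-oxabicyclo[2.2.1]heptan-3-one (formed in the flask) | CC1(C)[C@@]2(N=C=O)CC[C@]1(C)C(=O)O2 | intermediate
4 | (1S)-1,2,2-trimethyl-3-oxocyclopentane-1-carboxylic acid | CC1(C)C(=O)CC[C@]1(C)C(O)=O | intermediate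
5 | trimethylsilyl (1S)-1,2,2-trimethyl-3-oxocyclopentane-1-carboxylate (formed in the flask) | CC1(C)C(=O)CC[C@]1(C)C(=O)O[Si](C)(C)C | intermediate
6 | (1S,3S)-3-hydroxy-1,2,2-trimethylcyclopentane-1-carboxylic acid (hydroxyl trans to carboxyl) | CC1(C)[C@@H](O)CC[C@]1(C)C(O)=O | intermediate
7 | 1-[(1S,3S)-3-hydroxy-1,2,2-trimethylcyclopentyl]ethan-1-one | CC1(C)[C@@H](O)CC[C@]1(C)C(C)=O | intermediate
8 | dipotassium alkoxide enolate of 7 (formed in the flask) | CC1(C)[C@@H]([O-])CC[C@]1(C)C(=C)[O-].[K+].[K+] | intermediate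
9 | 1-[(1S,3S)-3-hydroxy-1,2,2-trimethylcyclopentyl]ethenyl trifluoromethanesulfonate | CC1(C)[C@@H](O)CC[C@]1(C)C(=C)OS(=O)(=O)C(F)(F)F | intermediate
10 | 1-[(1S,3R)-3-bromo-1,2,2-trimethylcyclopentyl]ethenyl trifluoromethanesulfonate (bromine cis to the vinyl group) | CC1(C)[C@H](Br)CC[C@]1(C)C(=C)OS(=O)(=O)C(F)(F)F | intermediate
11 | (1R,3R)-3-bromo-1-(3-ethoxybuta-1,3-dien-2-yl)-1,2,2-trimethylcyclopentane (formed in the flask) | CC1(C)[C@H](Br)CC[C@]1(C)C(=C)C(=C)OCC | intermediate
12 | 3-[(1R,3R)-3-bromo-1,2,2-trimethylcyclopentyl]but-3-en-2-one | CC1(C)[C@H](Br)CC[C@]1(C)C(=C)C(C)=O | intermediate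
13 | tert-butyl({3-[(1R,3R)-3-bromo-1,2,2-trimethylcyclopentyl]buta-1,3-dien-2-yl}oxy)dimethylsilane | CC1(C)[C@H](Br)CC[C@]1(C)C(=C)C(=C)O[Si](C)(C)C(C)(C)C | intermediate
14 | 3-methylcyclohex-2-en-1-one | CC1=CC(=O)CCC1 | starting material
15 | 3-methylcyclohexa-1,3-dien-1-yl acetate (formed in the flask) | CC1=CCCC(OC(C)=O)=C1 | intermediate
16 | rac-4-hydroxy-3-methylcyclohex-2-en-1-one | CC1=CC(=O)CCC1O | intermediate
17 | (4S)-4-hydroxy-3-methylcyclohex-2-en-1-one | CC1=CC(=O)CC[C@@H]1O | intermediate
18 | (4S)-4-[(tert-butyldimethylsilyl)oxy]-3-methylcyclohex-2-en-1-one | CC1=CC(=O)CC[C@@H]1O[Si](C)(C)C(C)(C)C | intermediate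
19 | (4aR,8S,8aS)-3-[(1R,3R)-3-bromo-1,2,2-trimethylcyclopentyl]-2,8-bis[(tert-butyldimethylsilyl)oxy]-8a-methyl-4,4a,6,7,8,8a-hexahydronaphthalen-5(1H)-one (cis-fused; 8-silyloxy cis to the 8a-methyl) | CC1(C)[C@H](Br)CC[C@]1(C)C1=C(O[Si](C)(C)C(C)(C)C)C[C@]2(C)[C@@H](O[Si](C)(C)C(C)(C)C)CCC(=O)[C@@H]2C1 | intermediate
20 | (4aR,8S,8aS)-3-[(1R,3R)-3-bromo-1,2,2-trimethylcyclopentyl]-8-[(tert-butyldimethylsilyl)oxy]-8a-methyl-1,4a,6,7,8,8a-hexahydronaphthalene-2,5-dione | CC1(C)[C@H](Br)CC[C@]1(C)C1=C[C@H]2C(=O)CC[C@H](O[Si](C)(C)C(C)(C)C)[C@@]2(C)CC1=O | intermediate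
21 | potassium dienolate of 20, delocalised over O-5, C-4a, C-4, C-3 and O-2 (formed in the flask) | CC1(C)[C@H](Br)CC[C@]1(C)C1=CC2=C([O-])CC[C@H](O[Si](C)(C)C(C)(C)C)[C@@]2(C)CC1=O.[K+] | intermediate
22 | (4aR,8S,8aR)-3-[(1R,3R)-3-bromo-1,2,2-trimethylcyclopentyl]-8-[(tert-butyldimethylsilyl)oxy]-4a-hydroxy-8a-methyl-1,4a,6,7,8,8a-hexahydronaphthalene-2,5-dione (trans-fused; 4a-hydroxyl trans to the 8a-methyl) | CC1(C)[C@H](Br)CC[C@]1(C)C1=C[C@]2(O)C(=O)CC[C@H](O[Si](C)(C)C(C)(C)C)[C@@]2(C)CC1=O | intermediate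
23 | (4aR,5R,8S,8aR)-3-[(1R,3R)-3-bromo-1,2,2-trimethylcyclopentyl]-8-[(tert-butyldimethylsilyl)oxy]-4a,5-dihydroxy-5,8a-dimethyl-4a,5,6,7,8,8a-hexahydronaphthalen-2(1H)-one | CC1(C)[C@H](Br)CC[C@]1(C)C1=C[C@]2(O)[C@](C)(O)CC[C@H](O[Si](C)(C)C(C)(C)C)[C@@]2(C)CC1=O | intermediate
24 | (4aR,5R,8S,8aR)-3-[(1R,3R)-3-bromo-1,2,2-trimethylcyclopentyl]-4a,5,8-trihydroxy-5,8a-dimethyl-4a,5,6,7,8,8a-hexahydronaphthalen-2(1H)-one (equatorial 8-hydroxyl) | CC1(C)[C@H](Br)CC[C@]1(C)C1=C[C@]2(O)[C@](C)(O)CC[C@H](O)[C@@]2(C)CC1=O | intermediate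
25 | (4aR,5R,8aS)-3-[(1R,3R)-3-bromo-1,2,2-trimethylcyclopentyl]-4a,5-dihydroxy-5,8a-dimethyl-1,4a,5,6,7,8a-hexahydronaphthalene-2,8-dione | CC1(C)[C@H](Br)CC[C@]1(C)C1=C[C@]2(O)[C@](C)(O)CCC(=O)[C@@]2(C)CC1=O | intermediate
26 | (4aR,5R,8R,8aR)-3-[(1R,3R)-3-bromo-1,2,2-trimethylcyclopentyl]-4a,5,8-trihydroxy-5,8a-dimethyl-4a,5,6,7,8,8a-hexahydronaphthalen-2(1H)-one (axial 8-hydroxyl) | CC1(C)[C@H](Br)CC[C@]1(C)C1=C[C@]2(O)[C@](C)(O)CC[C@@H](O)[C@@]2(C)CC1=O | intermediate
27 | (4aR,5R,8S,8aS)-8-bromo-3-[(1R,3R)-3-bromo-1,2,2-trimethylcyclopentyl]-4a,5-dihydroxy-5,8a-dimethyl-4a,5,6,7,8,8a-hexahydronaphthalen-2(1H)-one | CC1(C)[C@H](Br)CC[C@]1(C)C1=C[C@]2(O)[C@](C)(O)CC[C@H](Br)[C@@]2(C)CC1=O | target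

Total step count: 18. Longest linear sequence: 15 steps (steps 1–7 and 11–18).

The three steps most likely to fail

Step 11 (key step). Cycloaddition at the fully substituted β-carbon is slow, so protodesilylation of the diene, addition to the carbonyl group, or arrest after the first C–C bond may overtake ring closure; erosion of facial selectivity is the lesser concern. The fallback sets out from 13 and 18 and returns at 19, forming the two bonds in separate operations. Catalytic tert-butyldimethylsilyl triflimide (from HNTf2, 5 mol %) in CH2Cl2 at −78 °C should promote an intermolecular Mukaiyama–Michael addition anti to the C-8 silyloxy group, with silyl transfer to the C-5 oxygen, giving the open-chain vinyl ketone 1-[(1S,6S)-3,6-bis(tert-butyldimethylsilyloxy)-1-methylcyclohex-2-en-1-yl]-3-[(1R,3R)-3-bromo-1,2,2-trimethylcyclopentyl]but-3-en-2-one F1. A second, intramolecular Mukaiyama–Michael addition of its C-5 silyl enol ether to the vinyl ketone (Me2AlCl or TiCl4, CH2Cl2, −78 °C) closes the C-4–C-4a bond, the silyl group passes to the C-2 oxygen, and the route is rejoined at 19.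

Step 18. Substitution at the axial, neopentyl-type C-8 is slow, so elimination toward C-7, migration of the C-8a methyl, transannular ether formation by the 5-hydroxyl, or capture of the syn-diaxial 4a,8-diol as a cyclic phosphorane may compete. The fallback sets out from 26 and returns at 27, using that syn-diaxial diol as the activating device. SOCl2/pyridine at −20 °C should give the 4a,8-cyclic sulfite of 26 F2; RuCl3 (cat.)/NaIO4 in MeCN/H2O at 0 °C with short contact time oxidises it to the 4a,8-cyclic sulfate of 26 F3. Bu4NBr in THF opens the sulfate at the secondary C-8 with inversion to the tetrabutylammonium 4a-sulfate of 27 F4, and catalytic H2SO4 in wet THF cleaves the sulfate monoester to 27.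

Step 5. Rear-side attack at C-3' next to the quaternary C-2' is slow, so elimination to the cyclopentene or a 1,2-methyl shift may compete and inversion may be incomplete. The fallback sets out from 9 and returns at 10, separating activation from displacement. Tf2O/pyridine in CH2Cl2 at −40 °C converts 9 into 1-[(1S,3S)-1,2,2-trimethyl-3-(trifluoromethanesulfonyloxy)cyclopentyl]ethenyl trifluoromethanesulfonate F5, and Bu4NBr in toluene at −20 → 20 °C displaces the alkyl triflate with inversion to give 10.

Further compounds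
F1 | step 11 | 1-[(1S,6S)-3,6-bis(tert-butyldimethylsilyloxy)-1-methylcyclohex-2-en-1-yl]-3-[(1R,3R)-3-bromo-1,2,2-trimethylcyclopentyl]but-3-en-2-one | CC1(C)[C@H](Br)CC[C@]1(C)C(=C)C(=O)C[C@@]1(C)C=C(O[Si](C)(C)C(C)(C)C)CC[C@@H]1O[Si](C)(C)C(C)(C)C
F2 | step 18 | 4a,8-cyclic sulfite of triol 26 | CC1(C)[C@H](Br)CC[C@]1(C)C1=C[C@]2(OS3=O)[C@](C)(O)CC[C@@H](O3)[C@@]2(C)CC1=O
F3 | step 18 | 4a,8-cyclic sulfate of triol 26 | CC1(C)[C@H](Br)CC[C@]1(C)C1=C[C@]2(OS3(=O)=O)[C@](C)(O)CC[C@@H](O3)[C@@]2(C)CC1=O
F4 | step 18 | tetrabutylammonium 4a-sulfate of 27 | CC1(C)[C@H](Br)CC[C@]1(C)C1=C[C@]2(OS(=O)(=O)[O-])[C@](C)(O)CC[C@H](Br)[C@@]2(C)CC1=O.CCCC[N+](CCCC)(CCCC)CCCC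
F5 | step 5 | 1-[(1S,3S)-1,2,2-trimethyl-3-(trifluoromethanesulfonyloxy)cyclopentyl]ethenyl trifluoromethanesulfonate | CC1(C)[C@@H](OS(=O)(=O)C(F)(F)F)CC[C@]1(C)C(=C)OS(=O)(=O)C(F)(F)F
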